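**Retrosynthetic overview**

1. Target 16 comes from the (3R)-chroman bis-tosylate 15 by hydrolysis of both aryl sulfonates. Rings A and B are bought as benzenes; the dihydropyran ring (ring C) is the only ring made, and it is made last.
2. 15 comes from the acyclic, achiral aryl bromide 13 by disconnection of C4–C4a. Copper hydride-catalysed enantioselective hydroboration of the 2-arylallyl ether sets C3 and puts boron on the future C4; an intramolecular B-alkyl Suzuki–Miyaura coupling onto C4a–Br follows in the same flask.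
3. Enabling feature: C3, the only stereocentre, is a methine between C2 and C4 that carries ring B, so C3–C4 can be stored as the C=CH2 of a 2-arylallyl ether on O1. C4a lies between O1 and the 5-OMe oxygen and para to O7, so it can be bought as the C–Br of a mirror-symmetric 4-bromo-3,5-dioxygenated phenol.
4. 13 comes from the symmetric bromoresorcinol 8 (made from 6). One of its two equivalent hydroxyls takes a 1,1-dimethylallyl group from 9, the other takes alcohol 5. A Claisen rearrangement then puts the prenyl group on C6 only, because the other ortho carbon (C4a) is blocked by Br, and the freed 5-OH is methylated.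
5. 5 comes from aryl bromide 1 (tosylation, borylation) and 2-bromoallyl alcohol 4 by Suzuki–Miyaura coupling.

Key step: step 10

Remark: C3 of the target is (R) (CIP order CH2O > ring B carbon > C4 > H). The sense of induction of the (R)-DTBM-SEGPHOS copper hydride is assigned by analogy with α-substituted vinylarenes; the (S)-ligand is to be used instead if a first run on 13 shows the opposite sense.

**Route**

Step 1
Reactants: 1 4-bromo-3-methoxyphenol
Product: 2 4-bromo-3-methoxyphenyl 4-methylbenzenesulfonate
Conditions: TsCl, Et3N, DMAP (cat.), CH2Cl2, 0 °C to rt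
Reagents that add atoms: tosyl chloride, Cc1ccc(cc1)S(Cl)(=O)=O
Why: O-sulfonylation of the phenol gives an aryl tosylate that should tolerate the bases, palladium catalysts and copper hydride used later and is cleaved by hydroxide at the end.

Step 2
Reactants: 2 4-bromo-3-methoxyphenyl 4-methylbenzenesulfonate
Product: 3 3-methoxy-4-(4,4,5,5-tetramethyl-1,3,2-dioxaborolan-2-yl)phenyl 4-methylbenzenesulfonate
Conditions: B2pin2, Pd(dppf)Cl2 (3 mol %), KOAc, 1,4-dioxane, 90 °C
Reagents that add atoms: bis(pinacolato)diboron, CC1(C)OB(OC1(C)C)B1OC(C)(C)C(C)(C)O1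
Why: Miyaura borylation with Pd(dppf)Cl2 and KOAc is chemoselective for the C–Br bond over the aryl sulfonate.

Step 3
Reactants: 3 3-methoxy-4-(4,4,5,5-tetramethyl-1,3,2-dioxaborolan-2-yl)phenyl 4-methylbenzenesulfonate; 4 2-bromoprop-2-en-1-ol
Product: 5 4-(3-hydroxyprop-1-en-2-yl)-3-methoxyphenyl 4-methylbenzenesulfonate
Conditions: Pd(PPh3)4 (5 mol %), K2CO3, 1,4-dioxane/H2O, 80 °C
Reagents that add atoms: none
Why: Suzuki–Miyaura coupling of the arylboronate with the vinyl bromide should give the 2-arylallyl alcohol that carries ring B, C2, C3 and the future C4 as its =CH2 terminus.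

Step 4
Reactants: 6 4-bromo-3,5-dimethoxyphenol
Product: 7 4-bromo-3,5-dimethoxyphenyl 4-methylbenzenesulfonate
Conditions: TsCl, Et3N, DMAP (cat.), CH2Cl2, 0 °C to rt
Reagents that add atoms: tosyl chloride, Cc1ccc(cc1)S(Cl)(=O)=O
Why: O-sulfonylation masks the future 7-OH with a group that survives BBr3, which a silyl or acetal group would not.

Step 5
Reactants: 7 4-bromo-3,5-dimethoxyphenyl 4-methylbenzenesulfonate
Product: 8 4-bromo-3,5-dihydroxyphenyl 4-methylbenzenesulfonate
Conditions: BBr3 (3 equiv), CH2Cl2, −78 °C to rt; then H2O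
Reagents that add atoms: none
Why: Lewis acid ether cleavage with BBr3 removes both methyl groups, which are equivalent through the mirror plane containing C–Br and C–OTs, so no selectivity is needed.

Step 6
Reactants: 8 4-bromo-3,5-dihydroxyphenyl 4-methylbenzenesulfonate (threefold excess, to be recovered); 9 tert-butyl (2-methylbut-3-en-2-yl) carbonate
Product: 10 4-bromo-3-hydroxy-5-[(2-methylbut-3-en-2-yl)oxy]phenyl 4-methylbenzenesulfonate
Conditions: Pd(PPh3)4 (2 mol %), THF, 0 °C
Reagents that add atoms: none
Why: Palladium-catalysed decarboxylative allylic etherification (Tsuji–Trost) of a phenol with a tertiary allylic carbonate should give the branched 1,1-dimethylallyl ether under kinetic control, the two hydroxyls being equivalent and the hindered aryl bromide being inert to Pd(PPh3)4 at this temperature.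

Step 7
Reactants: 10 4-bromo-3-hydroxy-5-[(2-methylbut-3-en-2-yl)oxy]phenyl 4-methylbenzenesulfonate; 5 4-(3-hydroxyprop-1-en-2-yl)-3-methoxyphenyl 4-methylbenzenesulfonate
Product: 11 4-bromo-3-[(2-methylbut-3-en-2-yl)oxy]-5-({2-[2-methoxy-4-(tosyloxy)phenyl]prop-2-en-1-yl}oxy)phenyl 4-methylbenzenesulfonate
Conditions: PPh3, DIAD, THF, 0 °C to rt
Reagents that add atoms: none
Why: Mitsunobu etherification of the remaining phenol with the primary allylic alcohol forms the O1–C2 bond under neutral conditions, and because the 2-arylallyl unit is symmetric an SN2 or SN2' course leads to the same ether.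

Step 8
Reactants: 11 4-bromo-3-[(2-methylbut-3-en-2-yl)oxy]-5-({2-[2-methoxy-4-(tosyloxy)phenyl]prop-2-en-1-yl}oxy)phenyl 4-methylbenzenesulfonate
Product: 12 4-bromo-3-hydroxy-2-(3-methylbut-2-en-1-yl)-5-({2-[2-methoxy-4-(tosyloxy)phenyl]prop-2-en-1-yl}oxy)phenyl 4-methylbenzenesulfonate
Conditions: toluene, 110 °C (sealed tube)
Reagents that add atoms: none
Why: Aromatic Claisen rearrangement of the 1,1-dimethylallyl ether should deliver a linear prenyl group to C6, the only ortho carbon bearing hydrogen since the other is blocked by bromine, at a temperature well below that needed for the 2-arylallyl ether to rearrange.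

Step 9
Reactants: 12 4-bromo-3-hydroxy-2-(3-methylbut-2-en-1-yl)-5-({2-[2-methoxy-4-(tosyloxy)phenyl]prop-2-en-1-yl}oxy)phenyl 4-methylbenzenesulfonate
Product: 13 4-bromo-3-methoxy-2-(3-methylbut-2-en-1-yl)-5-({2-[2-methoxy-4-(tosyloxy)phenyl]prop-2-en-1-yl}oxy)phenyl 4-methylbenzenesulfonate
Conditions: MeI, K2CO3, DMF, rt
Reagents that add atoms: iodomethane, CI
Why: Williamson methylation of the newly freed phenol fixes the 5-OMe group between C4a–Br and the prenyl group.

Step 10
Reactants: 13 4-bromo-3-methoxy-2-(3-methylbut-2-en-1-yl)-5-({2-[2-methoxy-4-(tosyloxy)phenyl]prop-2-en-1-yl}oxy)phenyl 4-methylbenzenesulfonate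
Product: 15 (3R)-5-methoxy-3-[2-methoxy-4-(tosyloxy)phenyl]-6-(3-methylbut-2-en-1-yl)chroman-7-yl 4-methylbenzenesulfonate, via primary alkyl pinacolboronate 14 (not isolated)
Conditions: CuCl (5 mol %), (R)-DTBM-SEGPHOS (5.5 mol %), NaOtBu (10 mol %), HBpin (1.5 equiv), THF, rt to 40 °C; MeOH quench; then Pd(OAc)2 (5 mol %), RuPhos (10 mol %), aq K3PO4 (3 equiv), toluene, 90 °C, same flask
Reagents that add atoms: none
Why: A bisphosphine-ligated copper hydride, generated from CuCl, NaOtBu and HBpin, inserts the 1,1-disubstituted alkene with copper on the unsubstituted CH2 (the future C4) and hydride on the carbon bearing ring B, and σ-bond metathesis with HBpin releases primary boronate 14; once the alkene is consumed, zerovalent palladium adds oxidatively to the C4a–Br bond, the boronate is transferred to palladium with the help of aqueous K3PO4, and reductive elimination forms C4–C4a. The closest known reaction types are the copper hydride-catalysed enantioselective hydroboration of α-substituted vinylarenes and the intramolecular B-alkyl Suzuki–Miyaura coupling that closes benzo-fused six-membered rings. Ring C closes in the exo sense, the tethered CH2 being delivered to the arene carbon through a seven-membered aryl(alkyl)palladium chelate. The C3 stereocentre is set in the hydrocupration, where the chiral pocket of DTBM-SEGPHOS distinguishes the aryl from the aryloxymethyl substituent of the alkene, and it is not touched afterwards because it lies β to boron and carries no acidic hydrogen. The step needs site selectivity on ring A, secured by the bromine at C4a (C8 carries only hydrogen), regioselective Cu–H addition, secured by the 1,1-disubstitution that keeps copper off C3 and so prevents β-aryloxy elimination, and chemoselectivity over the prenyl group, whose trisubstituted alkene inserts into Cu–H far more slowly. Running the palladium cycle only after the copper cycle keeps the aryl–palladium species from a 5-exo Heck insertion into the alkene.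

Step 11
Reactants: 15 (3R)-5-methoxy-3-[2-methoxy-4-(tosyloxy)phenyl]-6-(3-methylbut-2-en-1-yl)chroman-7-yl 4-methylbenzenesulfonate
Product: 16 (3R)-3-(4-hydroxy-2-methoxyphenyl)-5-methoxy-6-(3-methylbut-2-en-1-yl)chroman-7-ol
Conditions: KOH (10 equiv), MeOH/THF/H2O, 65 °C, degassed; then aq NH4Cl
Reagents that add atoms: none
Why: Hydroxide attacks sulfur of both aryl sulfonates (sulfonate ester hydrolysis) to free the 7-OH and 4'-OH groups without touching the methyl ethers, the prenyl group or the non-acidic C3–H stereocentre.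

**Compound list**

1 | 4-bromo-3-methoxyphenol | COc1cc(O)ccc1Br | starting material
2 | 4-bromo-3-methoxyphenyl 4-methylbenzenesulfonate | COc1cc(OS(=O)(=O)c2ccc(C)cc2)ccc1Br | intermediate
3 | 3-methoxy-4-(4,4,5,5-tetramethyl-1,3,2-dioxaborolan-2-yl)phenyl 4-methylbenzenesulfonate | COc1cc(OS(=O)(=O)c2ccc(C)cc2)ccc1B1OC(C)(C)C(C)(C)O1 | intermediate
4 | 2-bromoprop-2-en-1-ol | OCC(Br)=C | starting material
5 | 4-(3-hydroxyprop-1-en-2-yl)-3-methoxyphenyl 4-methylbenzenesulfonate | COc1cc(OS(=O)(=O)c2ccc(C)cc2)ccc1C(=C)CO | intermediate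
6 | 4-bromo-3,5-dimethoxyphenol | COc1cc(O)cc(OC)c1Br | starting material
7 | 4-bromo-3,5-dimethoxyphenyl 4-methylbenzenesulfonate | COc1cc(OS(=O)(=O)c2ccc(C)cc2)cc(OC)c1Br | intermediate
8 | 4-bromo-3,5-dihydroxyphenyl 4-methylbenzenesulfonate | Oc1cc(OS(=O)(=O)c2ccc(C)cc2)cc(O)c1Br | intermediate
9 | tert-butyl (2-methylbut-3-en-2-yl) carbonate | C=CC(C)(C)OC(=O)OC(C)(C)C | starting material
10 | 4-bromo-3-hydroxy-5-[(2-methylbut-3-en-2-yl)oxy]phenyl 4-methylbenzenesulfonate | C=CC(C)(C)Oc1cc(OS(=O)(=O)c2ccc(C)cc2)cc(O)c1Br | intermediate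
11 | 4-bromo-3-[(2-methylbut-3-en-2-yl)oxy]-5-({2-[2-methoxy-4-(tosyloxy)phenyl]prop-2-en-1-yl}oxy)phenyl 4-methylbenzenesulfonate | C=CC(C)(C)Oc1cc(OS(=O)(=O)c2ccc(C)cc2)cc(OCC(=C)c2ccc(OS(=O)(=O)c3ccc(C)cc3)cc2OC)c1Br | intermediate
12 | 4-bromo-3-hydroxy-2-(3-methylbut-2-en-1-yl)-5-({2-[2-methoxy-4-(tosyloxy)phenyl]prop-2-en-1-yl}oxy)phenyl 4-methylbenzenesulfonate | CC(C)=CCc1c(OS(=O)(=O)c2ccc(C)cc2)cc(OCC(=C)c2ccc(OS(=O)(=O)c3ccc(C)cc3)cc2OC)c(Br)c1O | intermediate
13 | 4-bromo-3-methoxy-2-(3-methylbut-2-en-1-yl)-5-({2-[2-methoxy-4-(tosyloxy)phenyl]prop-2-en-1-yl}oxy)phenyl 4-methylbenzenesulfonate | CC(C)=CCc1c(OS(=O)(=O)c2ccc(C)cc2)cc(OCC(=C)c2ccc(OS(=O)(=O)c3ccc(C)cc3)cc2OC)c(Br)c1OC | intermediate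
14 | 4-bromo-3-methoxy-5-{[(2R)-2-[2-methoxy-4-(tosyloxy)phenyl]-3-(4,4,5,5-tetramethyl-1,3,2-dioxaborolan-2-yl)propyl]oxy}-2-(3-methylbut-2-en-1-yl)phenyl 4-methylbenzenesulfonate | COc1cc(OS(=O)(=O)c3ccc(C)cc3)ccc1[C@@H](CB2OC(C)(C)C(C)(C)O2)COc2cc(OS(=O)(=O)c3ccc(C)cc3)c(CC=C(C)C)c(OC)c2Br | intermediate
15 | (3R)-5-methoxy-3-[2-methoxy-4-(tosyloxy)phenyl]-6-(3-methylbut-2-en-1-yl)chroman-7-yl 4-methylbenzenesulfonate | COc1cc(OS(=O)(=O)c3ccc(C)cc3)ccc1[C@@H]1COc2cc(OS(=O)(=O)c3ccc(C)cc3)c(CC=C(C)C)c(OC)c2C1 | intermediate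
16 | (3R)-3-(4-hydroxy-2-methoxyphenyl)-5-methoxy-6-(3-methylbut-2-en-1-yl)chroman-7-ol | COc1cc(O)ccc1[C@@H]1COc2cc(O)c(CC=C(C)C)c(OC)c2C1 | target

**Step count and risks**

Total step count: 11. Longest linear sequence: 8 steps (steps 1, 2, 3, 7, 8, 9, 10, 11 from 1; equally steps 4 to 11 from 6).

Steps most likely to fail:

Risk 1, step 10. In the ring-closing stage, β-hydride elimination from the alkylpalladium intermediate or protodeboronation may outrun transmetalation and reductive elimination at the doubly ortho-substituted aryl–palladium centre, so that ring C does not close; in the first stage, enantioface discrimination may be incomplete. The fallback separates the two events and closes the ring with an organozinc instead of the boronate. It sets out from 13: the same copper hydride hydroboration is run and boronate 14 is isolated. Oxidation (NaBO3·4H2O, THF/H2O) should give the (2S)-primary alcohol F1, where enantiomeric purity can be checked and, if needed, raised by crystallisation. Iodination (I2, PPh3, imidazole, CH2Cl2) should give the (2R)-primary iodide F2. Zinc insertion into the C–I bond only (Zn dust, LiCl, THF) should give the (2R)-alkylzinc iodide F3. Intramolecular Negishi coupling onto C4a–Br (Pd(OAc)2, SPhos, THF, 50 °C) then returns to the route at 15.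

Risk 2, step 6. The palladium catalyst may re-ionise the first-formed tertiary ether, with drift to the linear prenyl ether, and a second etherification may give the bis-ether. The fallback replaces π-allyl chemistry by propargylation and semi-hydrogenation. It sets out from 8: copper-catalysed O-alkylation with 3-chloro-3-methylbut-1-yne (CuCl2·2H2O cat., DBU, MeCN, 0 °C, 8 in excess) should give the 1,1-dimethylpropargyl ether F4. Semi-hydrogenation (H2, Pd/CaCO3 poisoned with Pb(OAc)2, quinoline, EtOAc) then returns to the route at 10.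

Risk 3, step 8. At the temperature needed for prenyl migration in the fully elaborated ether 11, the electron-rich styrene unit may degrade, the second allyl ether may begin to rearrange, or the tertiary ether may ionise with loss of the C5 unit before C6 is reached. The fallback moves the rearrangement ahead of the fragment union. It sets out from 10: heating (toluene, 110 °C) before the second ether is attached should give the prenylated bromoresorcinol F5. Mitsunobu reaction with 5 (PPh3, DIAD, THF) is then expected to take place at the hydroxyl flanked by Br and H and not at the one buttressed by Br and the prenyl group, returning to the route at 12.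

Further compounds
F1 | step 10 | 4-bromo-5-{[(2S)-3-hydroxy-2-[2-methoxy-4-(tosyloxy)phenyl]propyl]oxy}-3-methoxy-2-(3-methylbut-2-en-1-yl)phenyl 4-methylbenzenesulfonate | COc1cc(OS(=O)(=O)c3ccc(C)cc3)ccc1[C@@H](CO)COc2cc(OS(=O)(=O)c3ccc(C)cc3)c(CC=C(C)C)c(OC)c2Br
F2 | step 10 | 4-bromo-5-{[(2R)-3-iodo-2-[2-methoxy-4-(tosyloxy)phenyl]propyl]oxy}-3-methoxy-2-(3-methylbut-2-en-1-yl)phenyl 4-methylbenzenesulfonate | COc1cc(OS(=O)(=O)c3ccc(C)cc3)ccc1[C@@H](CI)COc2cc(OS(=O)(=O)c3ccc(C)cc3)c(CC=C(C)C)c(OC)c2Br
F3 | step 10 | {(2R)-3-[2-bromo-3-methoxy-4-(3-methylbut-2-en-1-yl)-5-(tosyloxy)phenoxy]-2-[2-methoxy-4-(tosyloxy)phenyl]propyl}zinc iodide | COc1cc(OS(=O)(=O)c3ccc(C)cc3)ccc1[C@@H](C[Zn]I)COc2cc(OS(=O)(=O)c3ccc(C)cc3)c(CC=C(C)C)c(OC)c2Br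
F4 | step 6 | 4-bromo-3-hydroxy-5-[(2-methylbut-3-yn-2-yl)oxy]phenyl 4-methylbenzenesulfonate | C#CC(C)(C)Oc1cc(OS(=O)(=O)c2ccc(C)cc2)cc(O)c1Br
F5 | step 8 | 4-bromo-3,5-dihydroxy-2-(3-methylbut-2-en-1-yl)phenyl 4-methylbenzenesulfonate | CC(C)=CCc1c(OS(=O)(=O)c2ccc(C)cc2)cc(O)c(Br)c1O
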